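**Retrosynthetic overview**

1. Target 25 ⇐ O-methylation of phenol 24 ⇐ intramolecular 1,6-oxa-Michael addition of the C2 hydroxyl onto a p-quinone methide (23) made from diol 21; this closes the oxolane and sets C5.
2. Diol 21 ⇐ lactone 15 + aryllithium 19 (from 2,6-dimethoxyphenol), then ketone reduction.
3. Lactone 15 ⇐ aldehyde ester 10 + aryltitanium 13 (from 4-bromo-1,2-dimethoxybenzene); Felkin–Anh addition sets C2.
4. Aldehyde 10 ⇐ imide 8 ⇐ alkylation of propanoyl imide 4 with (S)-lactate triflate 6; this sets C3 and C4.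
5. Ring order: the γ-lactone of 15 is formed first and opened again in step 8; the oxolane of the target is the only ring closed for good, in the last step.

Assumption: a one-flask operation with several additions counts as one step; centres that are destroyed later (acetal carbon of the 1-ethoxyethyl group, lactol carbon, C4 carbinol of 21) are carried as mixtures.

**Step 1**
Reactants: 1 (4R)-4-benzyl-5,5-dimethyl-1,3-oxazolidin-2-one; 2 propanoyl chloride
Product: 4 (4R)-4-benzyl-5,5-dimethyl-3-propanoyl-1,3-oxazolidin-2-one, via N-lithio oxazolidinone 3 (not isolated)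
Conditions: n-BuLi, THF, −78 °C; then 2, −78 → 0 °C
Reagents that add atoms: none
Why: N-acylation of the lithiated oxazolidinone gives the imide whose auxiliary will control C3; no stereocentre is formed.

**Step 2**
Reactants: 5 tert-butyl (2S)-2-hydroxypropanoate
Product: 6 tert-butyl (2S)-2-[(trifluoromethanesulfonyl)oxy]propanoate
Conditions: Tf2O, 2,6-lutidine, CH2Cl2, −78 → 0 °C (used at once)
Reagents that add atoms: trifluoromethanesulfonic anhydride, O=S(=O)(OS(=O)(=O)C(F)(F)F)C(F)(F)F
Why: O-sulfonylation occurs at oxygen, so the (S) centre of L-lactate is retained and becomes a defined SN2 electrophile.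

**Step 3**
Reactants: 4 (4R)-4-benzyl-5,5-dimethyl-3-propanoyl-1,3-oxazolidin-2-one; 6 tert-butyl (2S)-2-[(trifluoromethanesulfonyl)oxy]propanoate
Product: 8 tert-butyl (2S,3S)-4-[(4R)-4-benzyl-5,5-dimethyl-2-oxo-1,3-oxazolidin-3-yl]-2,3-dimethyl-4-oxobutanoate, via sodium enolate 7 (not isolated)
Conditions: NaN(SiMe3)2, THF, −78 °C; then 6, −78 → −40 °C
Reagents that add atoms: none
Why: Evans-type auxiliary-controlled enolate alkylation: the chelated (Z)-enolate is attacked on the face away from the benzyl group, which sets the centre next to the imide as (S), and SN2 displacement of the triflate with inversion makes the former lactate carbon the (S) centre next to the ester.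

**Step 4**
Reactants: 8 tert-butyl (2S,3S)-4-[(4R)-4-benzyl-5,5-dimethyl-2-oxo-1,3-oxazolidin-3-yl]-2,3-dimethyl-4-oxobutanoate
Product: 10 tert-butyl (2S,3S)-2,3-dimethyl-4-oxobutanoate, via hemiaminal 9 (not isolated)
Conditions: i-Bu2AlH (1.2 equiv), CH2Cl2, −78 °C; aq. KNaC4H4O6 work-up, 0 °C (aldehyde used crude)
Reagents that add atoms: none
Why: partial reduction of the N-acyl 5,5-dimethyloxazolidinone: the gem-dimethyl group blocks ring opening, the N,O-hemiaminal survives at −78 °C and collapses on work-up to the aldehyde, the hindered tert-butyl ester is left alone and no stereocentre is touched.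

**Step 5**
Reactants: 10 tert-butyl (2S,3S)-2,3-dimethyl-4-oxobutanoate; 11 4-bromo-1,2-dimethoxybenzene
Product: 15 (3S,4S,5R)-5-(3,4-dimethoxyphenyl)-3,4-dimethyloxolan-2-one, via ArMgBr 12 (not isolated), via ArTi(Oi-Pr)3 13 (not isolated), via hydroxy ester 14 (not isolated)
Conditions: 11, Mg, THF, 23 °C; ClTi(Oi-Pr)3, −78 °C; then 10, −78 → −20 °C; aq. NH4Cl; then KOt-Bu (0.2 equiv), THF, 0 °C
Reagents that add atoms: none
Why: Felkin–Anh 1,2-addition of the non-basic aryltitanium to the α-methyl aldehyde (aryl anti to the larger C3 substituent, passing the small hydrogen) gives the syn alcohol with the new carbinol centre (R), and base-catalysed intramolecular transesterification closes the γ-lactone, whose α-methyl stays in the more stable trans position.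

**Step 6**
Reactants: 16 2,6-dimethoxyphenol
Product: 17 4-bromo-2,6-dimethoxyphenol
Conditions: NBS, CHCl3, −45 → 0 °C
Reagents that add atoms: N-bromosuccinimide, O=C1CCC(=O)N1Br
Why: electrophilic aromatic bromination goes para to the hydroxyl because both ortho positions carry methoxy groups.

**Step 7**
Reactants: 17 4-bromo-2,6-dimethoxyphenol
Product: 18 5-bromo-2-(1-ethoxyethoxy)-1,3-dimethoxybenzene
Conditions: ethyl vinyl ether, PPTS (5 mol%), CH2Cl2, 23 °C
Reagents that add atoms: ethyl vinyl ether, C=COCC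
Why: acid-catalysed addition of the phenol to the enol ether gives a mixed acetal that survives organolithium and hydride reagents but falls off under mild acid; its acetal carbon is formed racemic and is removed in step 9.

**Step 8**
Reactants: 18 5-bromo-2-(1-ethoxyethoxy)-1,3-dimethoxybenzene; 15 (3S,4S,5R)-5-(3,4-dimethoxyphenyl)-3,4-dimethyloxolan-2-one
Product: 21 (1R,2S,3S,4RS)-1-(3,4-dimethoxyphenyl)-4-[4-(1-ethoxyethoxy)-3,5-dimethoxyphenyl]-2,3-dimethylbutane-1,4-diol, via ArLi 19 (not isolated), via lactol 20 (not isolated)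
Conditions: 18, n-BuLi, THF, −78 °C; then 15, −78 °C; then MeOH, NaBH4, −78 → 0 °C
Reagents that add atoms: none
Why: bromine–lithium exchange, a single nucleophilic addition to the lactone (the lithium lactolate does not collapse at −78 °C) and NaBH4 reduction of the ring-opened hydroxy ketone give the 1,4-diol; the new benzylic carbinol forms as both epimers, which is harmless because that carbon becomes planar in step 9.

**Step 9**
Reactants: 21 (1R,2S,3S,4RS)-1-(3,4-dimethoxyphenyl)-4-[4-(1-ethoxyethoxy)-3,5-dimethoxyphenyl]-2,3-dimethylbutane-1,4-diol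
Product: 25 (2R,3S,4S,5S)-2-(3,4-dimethoxyphenyl)-3,4-dimethyl-5-(3,4,5-trimethoxyphenyl)oxolane, via phenolic diol 22 (not isolated), via quinone methide 23 (not isolated), via phenol 24 (not isolated)
Conditions: CSA (10 mol%), MeOH (5 equiv), CH2Cl2, 0 °C, 30 min; then solvent exchange, K2CO3, MeI, acetone, 50 °C (one flask)
Reagents that add atoms: iodomethane, CI
Why: acetal cleavage frees the phenol, acid-catalysed loss of water from the p-hydroxybenzylic alcohol gives the p-quinone methide, and the C1 hydroxyl closes the oxolane by intramolecular 1,6-oxa-Michael addition (5-exo) in which allylic strain holds the C–H of the methyl-bearing neighbour in the plane of the exocyclic alkene so the aryl group ends trans to that methyl (also the thermodynamic outcome); Williamson O-methylation in the same flask gives the target.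

**Compound list**

1 | (4R)-4-benzyl-5,5-dimethyl-1,3-oxazolidin-2-one | O=C1N[C@H](Cc2ccccc2)C(C)(C)O1 | starting material
2 | propanoyl chloride | CCC(=O)Cl | starting material
3 | lithium (4R)-4-benzyl-5,5-dimethyl-2-oxo-1,3-oxazolidin-3-ide | [Li+].O=C1[N-][C@H](Cc2ccccc2)C(C)(C)O1 | intermediate
4 | (4R)-4-benzyl-5,5-dimethyl-3-propanoyl-1,3-oxazolidin-2-one | CCC(=O)N1[C@H](Cc2ccccc2)C(C)(C)OC1=O | intermediate
5 | tert-butyl (2S)-2-hydroxypropanoate | C[C@H](O)C(=O)OC(C)(C)C | starting material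
6 | tert-butyl (2S)-2-[(trifluoromethanesulfonyl)oxy]propanoate | C[C@H](OS(=O)(=O)C(F)(F)F)C(=O)OC(C)(C)C | intermediate
7 | sodium (1Z)-1-[(4R)-4-benzyl-5,5-dimethyl-2-oxo-1,3-oxazolidin-3-yl]prop-1-en-1-olate | [Na+].C/C=C(\[O-])N1[C@H](Cc2ccccc2)C(C)(C)OC1=O | intermediate
8 | tert-butyl (2S,3S)-4-[(4R)-4-benzyl-5,5-dimethyl-2-oxo-1,3-oxazolidin-3-yl]-2,3-dimethyl-4-oxobutanoate | CC(C)(C)OC(=O)[C@@H](C)[C@H](C)C(=O)N1[C@H](Cc2ccccc2)C(C)(C)OC1=O | intermediate
9 | tert-butyl (2S,3S,4RS)-4-[(4R)-4-benzyl-5,5-dimethyl-2-oxo-1,3-oxazolidin-3-yl]-4-hydroxy-2,3-dimethylbutanoate (N,O-hemiaminal, present as its aluminium alkoxide) | CC(C)(C)OC(=O)[C@@H](C)[C@H](C)C(O)N1[C@H](Cc2ccccc2)C(C)(C)OC1=O | intermediate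
10 | tert-butyl (2S,3S)-2,3-dimethyl-4-oxobutanoate | CC(C)(C)OC(=O)[C@@H](C)[C@H](C)C=O | intermediate
11 | 4-bromo-1,2-dimethoxybenzene | COc1ccc(Br)cc1OC | starting material
12 | (3,4-dimethoxyphenyl)magnesium bromide | COc1ccc([Mg]Br)cc1OC | intermediate
13 | (3,4-dimethoxyphenyl)titanium triisopropoxide | COc1ccc([Ti](OC(C)C)(OC(C)C)OC(C)C)cc1OC | intermediate
14 | tert-butyl (2S,3S,4R)-4-(3,4-dimethoxyphenyl)-4-hydroxy-2,3-dimethylbutanoate | COc1ccc([C@H](O)[C@@H](C)[C@H](C)C(=O)OC(C)(C)C)cc1OC | intermediate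
15 | (3S,4S,5R)-5-(3,4-dimethoxyphenyl)-3,4-dimethyloxolan-2-one (aryl and 4-methyl cis, the two methyls trans) | COc1ccc([C@@H]2OC(=O)[C@@H](C)[C@@H]2C)cc1OC | intermediate
16 | 2,6-dimethoxyphenol | COc1cccc(OC)c1O | starting material
17 | 4-bromo-2,6-dimethoxyphenol | COc1cc(Br)cc(OC)c1O | intermediate
18 | 5-bromo-2-(1-ethoxyethoxy)-1,3-dimethoxybenzene (racemic at the acetal carbon) | CCOC(C)Oc1c(OC)cc(Br)cc1OC | intermediate
19 | [4-(1-ethoxyethoxy)-3,5-dimethoxyphenyl]lithium | [Li]c1cc(OC)c(OC(C)OCC)c(OC)c1 | intermediate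
20 | (3S,4S,5R)-5-(3,4-dimethoxyphenyl)-2-[4-(1-ethoxyethoxy)-3,5-dimethoxyphenyl]-3,4-dimethyloxolan-2-ol (lactol, in equilibrium with the γ-hydroxy ketone) | COc1ccc([C@@H]2OC(O)(c3cc(OC)c(OC(C)OCC)c(OC)c3)[C@@H](C)[C@@H]2C)cc1OC | intermediate
21 | (1R,2S,3S,4RS)-1-(3,4-dimethoxyphenyl)-4-[4-(1-ethoxyethoxy)-3,5-dimethoxyphenyl]-2,3-dimethylbutane-1,4-diol | COc1ccc([C@H](O)[C@@H](C)[C@H](C)C(O)c2cc(OC)c(OC(C)OCC)c(OC)c2)cc1OC | intermediate
22 | (1R,2S,3S,4RS)-1-(3,4-dimethoxyphenyl)-4-(4-hydroxy-3,5-dimethoxyphenyl)-2,3-dimethylbutane-1,4-diol | COc1ccc([C@H](O)[C@@H](C)[C@H](C)C(O)c2cc(OC)c(O)c(OC)c2)cc1OC | intermediate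
23 | 4-[(2R,3S,4R)-4-(3,4-dimethoxyphenyl)-4-hydroxy-2,3-dimethylbutylidene]-2,6-dimethoxycyclohexa-2,5-dien-1-one | COc1ccc([C@H](O)[C@@H](C)[C@H](C)C=C2C=C(OC)C(=O)C(OC)=C2)cc1OC | intermediate
24 | 4-[(2S,3S,4S,5R)-5-(3,4-dimethoxyphenyl)-3,4-dimethyloxolan-2-yl]-2,6-dimethoxyphenol | COc1ccc([C@@H]2O[C@H](c3cc(OC)c(O)c(OC)c3)[C@@H](C)[C@@H]2C)cc1OC | intermediate
25 | (2R,3S,4S,5S)-2-(3,4-dimethoxyphenyl)-3,4-dimethyl-5-(3,4,5-trimethoxyphenyl)oxolane (2-aryl cis to 3-methyl, methyls trans, 5-aryl trans to 4-methyl) | COc1ccc([C@@H]2O[C@H](c3cc(OC)c(OC)c(OC)c3)[C@@H](C)[C@@H]2C)cc1OC | target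

**Totals**

Total step count: 9.
Longest linear sequence: 6 (step 1 or 2, then 3, 4, 5, 8, 9). Steps 6 and 7 build the second aryl unit in parallel, and steps 1 and 2 run in parallel with each other.

**Steps most likely to fail, with fallbacks**

Step 4 (the tert-butyl ester may be over-reduced, or the α-methyl aldehyde may epimerise). The fallback sets out from 8: thiolysis with LiSEt (EtSH, n-BuLi, THF, 0 °C) releases auxiliary 1 and gives the thioester tert-butyl (2S,3S)-4-(ethylsulfanyl)-2,3-dimethyl-4-oxobutanoate F1. Fukuyama reduction (Et3SiH, Pd/C, acetone, 23 °C) stops cleanly at the aldehyde and comes back to the route at 10.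

Step 5 (substrate-controlled facial selectivity is only moderate, perhaps 5:1, and the wrong epimer gives the trans lactone). The fallback sets out from 10: plain addition of 12 (THF, −78 °C) gives the epimer mixture tert-butyl (2S,3S,4RS)-4-(3,4-dimethoxyphenyl)-4-hydroxy-2,3-dimethylbutanoate F2. Dess–Martin oxidation gives the ketone tert-butyl (2S,3S)-4-(3,4-dimethoxyphenyl)-2,3-dimethyl-4-oxobutanoate F3. Reagent-controlled reduction with 2-methyl-CBS-oxazaborolidine (enantiomer giving the drawn alcohol) and BH3·SMe2 (toluene, −20 °C) then sets the (4R) carbinol against the Felkin bias of the ketone and comes back to the route at 14, which is lactonised to 15 as before.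

Step 9 (acid can also ionise the dimethoxybenzylic C–O bond, which would epimerise C2 or lead to aryltetralin by Friedel–Crafts closure, and three events share one flask). The fallback sets out from 15: i-Bu2AlH (CH2Cl2, −78 °C) gives the lactol (3S,4S,5R)-5-(3,4-dimethoxyphenyl)-3,4-dimethyloxolan-2-ol F4. Its oxocarbenium ion (Sc(OTf)3, 10 mol%, CH2Cl2, −40 °C) is then trapped by 2,6-dimethoxyphenol 16 in a Friedel–Crafts C-arylation para to the hydroxyl and anti to the neighbouring methyl. This comes back to the route at 24, which is methylated (K2CO3, MeI, acetone) to 25.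

**Further compounds**

F1 | step 4 | tert-butyl (2S,3S)-4-(ethylsulfanyl)-2,3-dimethyl-4-oxobutanoate | CCSC(=O)[C@@H](C)[C@H](C)C(=O)OC(C)(C)C
F2 | step 5 | tert-butyl (2S,3S,4RS)-4-(3,4-dimethoxyphenyl)-4-hydroxy-2,3-dimethylbutanoate | COc1ccc(C(O)[C@@H](C)[C@H](C)C(=O)OC(C)(C)C)cc1OC
F3 | step 5 | tert-butyl (2S,3S)-4-(3,4-dimethoxyphenyl)-2,3-dimethyl-4-oxobutanoate | COc1ccc(C(=O)[C@@H](C)[C@H](C)C(=O)OC(C)(C)C)cc1OC
F4 | step 9 | (3S,4S,5R)-5-(3,4-dimethoxyphenyl)-3,4-dimethyloxolan-2-ol | COc1ccc([C@@H]2OC(O)[C@@H](C)[C@@H]2C)cc1OC
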